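**Plan**

- Cuts (flavanone numbering): first O1–C2 of ring C, then C4–C4a, which releases ring A as a phloroglucinol anion equivalent, and last C1'–C2' and C5'–C6' of ring B together.
- Enabling feature: in ring B, C1' (the carbon carrying C2) is ortho to O2' and para to O4'. A butadiene oxygenated twice at C1 and once at C3 leaves exactly this pattern on an acyl alkyne. The prenylated carbons C3' and C5' correspond to the α- and γ-carbons of acetoacetate.
- Forward order: both prenyl groups go onto methyl acetoacetate. The derived bis(silyloxy) ketene acetal diene and a glycerate-derived ethynyl ketone (carbonyl = C2) build ring B. Ring A is then added intact at C4, and ring C closes last.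
- Stereochemistry: C3 is bought as methyl (S)-isopropylideneglycerate and none of its bonds is broken. C2 is set syn (2S) by Felkin–Anh reduction and becomes 2R on ring closure, where inversion and ionisation both lead to the diequatorial 2,3-trans ring fixed by C3.

Key step: step 7

Assumption: the SMILES is read as the (2R,3R), 2,3-trans dihydroflavonol. Flavanone numbering is used for the corresponding atoms of all intermediates; prenyl = 3-methylbut-2-en-1-yl, MOM = methoxymethyl.

**Route**

Step 1
Reactants: 1 methyl acetoacetate; 2 prenyl bromide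
Product: 4 methyl 7-methyl-3-oxooct-6-enoate, via acetoacetate dianion 3 (not isolated)
Conditions: NaH, THF, 0 °C; n-BuLi, 0 °C; then 2 (1 equiv), 0 °C to rt
Reagents that add atoms: none
Why: γ-Alkylation of the acetoacetate dianion, in which the carbanion formed last is much the more nucleophilic site, so one equivalent of the allylic bromide reacts by SN2 at C4 only and places the future C5' prenyl group.

Step 2
Reactants: 4 methyl 7-methyl-3-oxooct-6-enoate; 2 prenyl bromide
Product: 5 methyl 7-methyl-2-prenyl-3-oxooct-6-enoate (racemic)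
Conditions: K2CO3, acetone, reflux
Reagents that add atoms: none
Why: Classical acetoacetic ester C-alkylation at the doubly activated C2 (future C3'), where one equivalent of halide and the greater hindrance of the product should limit double alkylation; the new centre disappears in step 3.

Step 3
Reactants: 5 methyl 7-methyl-2-prenyl-3-oxooct-6-enoate
Product: 6 methyl 7-methyl-2-prenyl-3-(trimethylsilyloxy)octa-2,6-dienoate (E/Z mixture)
Conditions: Me3SiCl, Et3N, toluene, rt
Reagents that add atoms: chlorotrimethylsilane, C[Si](C)(C)Cl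
Why: Soft enolisation and O-silylation of a β-keto ester, the standard first stage towards 1,3-bis(silyloxy)dienes; the enol ether geometry does not matter because the next step redefines the π system.

Step 4
Reactants: 6 methyl 7-methyl-2-prenyl-3-(trimethylsilyloxy)octa-2,6-dienoate
Product: 8 (3Z)-1-methoxy-2,4-diprenyl-1,3-bis(trimethylsilyloxy)buta-1,3-diene, via lithium dienolate 7 (not isolated)
Conditions: LiN(i-Pr)2, THF, −78 °C; Me3SiCl, −78 °C to rt
Reagents that add atoms: chlorotrimethylsilane, C[Si](C)(C)Cl
Why: Kinetic γ-deprotonation of the β-silyloxy enoate and O-silylation of the extended enolate (silyl ketene acetal formation), the standard second stage for this diene class, which for steric reasons should place the C4 chain trans to C2.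

Step 5
Reactants: 9 methyl (S)-2,2-dimethyl-1,3-dioxolane-4-carboxylate
Product: 10 (S)-N-methoxy-N,2,2-trimethyl-1,3-dioxolane-4-carboxamide
Conditions: MeNH(OMe)·HCl, i-PrMgCl, THF, −20 to 0 °C
Reagents that add atoms: N,O-dimethylhydroxylamine hydrochloride, CNOC.Cl
Why: Weinreb amide formation by direct aminolysis of the ester with the magnesium amide, run below 0 °C where the α-alkoxy stereocentre of glycerate derivatives is not deprotonated.

Step 6
Reactants: 10 (S)-N-methoxy-N,2,2-trimethyl-1,3-dioxolane-4-carboxamide; 11 ethynylmagnesium bromide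
Product: 13 1-[(4S)-2,2-dimethyl-1,3-dioxolan-4-yl]prop-2-yn-1-one, via magnesium tetrahedral adduct 12 (not isolated)
Conditions: THF, 0 °C; inverse quench into cold 1 M HCl
Reagents that add atoms: none
Why: Weinreb ketone synthesis, in which the chelated adduct survives until the quench so that only one acetylide adds, and the cold acid keeps the released amine protonated so that it cannot add to the terminal ynone.

Step 7
Reactants: 8 (3Z)-1-methoxy-2,4-diprenyl-1,3-bis(trimethylsilyloxy)buta-1,3-diene; 13 1-[(4S)-2,2-dimethyl-1,3-dioxolan-4-yl]prop-2-yn-1-one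
Product: 16 (2,4-dihydroxy-3,5-diprenylphenyl)[(4S)-2,2-dimethyl-1,3-dioxolan-4-yl]methanone, via cyclohexa-1,4-diene cycloadduct 14 (not isolated), via bis(trimethylsilyl) aryl ether 15 (not isolated)
Conditions: 8 in excess, toluene, rt to 80 °C, no Lewis acid; then MeOH, citric acid (cat.), rt
Reagents that add atoms: none
Why: The diene is a vinylogous silyl ketene acetal with its largest HOMO coefficient at the prenyl-bearing terminus (future C5'), and the ynone has its largest LUMO coefficient at the unsubstituted alkyne carbon (future C6'), so C5'–C6' forms ahead of C2'–C1', either in an asynchronous concerted [4+2] or as a Mukaiyama–Michael addition followed by collapse of the allenolate onto the silyloxycarbenium carbon. The closest known reaction type is the Diels–Alder benzannulation of 1,1-dialkoxy- and 1-alkoxy-1,3-bis(silyloxy)buta-1,3-dienes with acetylenic ketones and esters, which gives acylresorcinol derivatives in this same orientation. Ring B is the only ring closed, in a six-membered [4+2] mode with four carbons from the acetoacetate chain and two from the alkyne; adduct 14 then loses methanol by 1,4-elimination (OMe from C2', H from C5') to give arene 15, and methanolysis of the two aryl silyl ethers gives 16. No lasting stereocentre is created, because the two sp3 ring carbons of 14 vanish on aromatisation, and the spectator C3 is protected from enolisation by the neutral medium. The selectivity needed is regiochemical, and it is secured by the matched donor–acceptor polarisation of the partners, by the terminal alkyne offering an unhindered carbon to the crowded diene terminus, and by the (3Z) geometry, which turns the C4 chain outward so that the s-cis conformer stays accessible. Methanol rather than silanol should leave the mixed ketal carbon because the methoxy oxygen is the more basic one, and omitting Lewis acids avoids attack of the diene on the ketone carbonyl.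

Step 8
Reactants: 16 (2,4-dihydroxy-3,5-diprenylphenyl)[(4S)-2,2-dimethyl-1,3-dioxolan-4-yl]methanone
Product: 17 [2,4-bis(methoxymethoxy)-3,5-diprenylphenyl][(4S)-2,2-dimethyl-1,3-dioxolan-4-yl]methanone
Conditions: MOMCl, i-Pr2NEt, n-Bu4NI (cat.), CH2Cl2, 0 °C to reflux
Reagents that add atoms: chloromethyl methyl ether, COCCl
Why: O-alkylation of both phenols, with iodide catalysis helping the hydrogen-bonded and flanked O2'–H, uses only an amine base that is too weak to enolise the ketone, so C3 is preserved.

Step 9
Reactants: 17 [2,4-bis(methoxymethoxy)-3,5-diprenylphenyl][(4S)-2,2-dimethyl-1,3-dioxolan-4-yl]methanone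
Product: 18 (S)-[2,4-bis(methoxymethoxy)-3,5-diprenylphenyl][(4S)-2,2-dimethyl-1,3-dioxolan-4-yl]methanol (syn)
Conditions: LiBH(s-Bu)3, THF, −78 °C
Reagents that add atoms: none
Why: Felkin–Anh-controlled reduction, in which the bulky non-chelating hydride approaches anti to the perpendicular C3–O bond and past C3–H, should give the syn (2S) carbinol that the trans dioxolane of the next step requires.

Step 10
Reactants: 18 (S)-[2,4-bis(methoxymethoxy)-3,5-diprenylphenyl][(4S)-2,2-dimethyl-1,3-dioxolan-4-yl]methanol
Product: 19 {(4S,5S)-5-[2,4-bis(methoxymethoxy)-3,5-diprenylphenyl]-2,2-dimethyl-1,3-dioxolan-4-yl}methanol (trans)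
Conditions: camphorsulfonic acid (cat.), dry acetone, rt
Reagents that add atoms: none
Why: Acid-catalysed acetonide migration under thermodynamic control, in which reversible ketal opening lets the isopropylidene group settle on the syn O2/O3 pair as the favoured trans-4,5-disubstituted dioxolane and frees the primary C4 hydroxyl; only bonds to the ketal carbon break, so C3 is untouched, and aryl MOM ethers react far more slowly than a ketal.

Step 11
Reactants: 19 {(4S,5S)-5-[2,4-bis(methoxymethoxy)-3,5-diprenylphenyl]-2,2-dimethyl-1,3-dioxolan-4-yl}methanol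
Product: 20 (4R,5S)-5-[2,4-bis(methoxymethoxy)-3,5-diprenylphenyl]-2,2-dimethyl-1,3-dioxolane-4-carbaldehyde
Conditions: Dess–Martin periodinane, NaHCO3, CH2Cl2, 0 °C to rt
Reagents that add atoms: none
Why: Buffered Dess–Martin oxidation of a primary alcohol leaves alkenes, MOM ethers and the ketal alone, and the aldehyde α-carbon (C3) already sits in the more stable trans dioxolane, so it has no driving force to epimerise.

Step 12
Reactants: 21 phloroglucinol
Product: 22 1,3,5-tris(methoxymethoxy)benzene
Conditions: MOMCl, i-Pr2NEt, CH2Cl2, 0 °C to rt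
Reagents that add atoms: chloromethyl methyl ether, COCCl
Why: Williamson-type O-alkylation of three equivalent phenols, a standard protection that also installs the directing groups for the lithiation.

Step 13
Reactants: 22 1,3,5-tris(methoxymethoxy)benzene; 20 (4R,5S)-5-[2,4-bis(methoxymethoxy)-3,5-diprenylphenyl]-2,2-dimethyl-1,3-dioxolane-4-carbaldehyde
Product: 24 {(4S,5S)-5-[2,4-bis(methoxymethoxy)-3,5-diprenylphenyl]-2,2-dimethyl-1,3-dioxolan-4-yl}[2,4,6-tris(methoxymethoxy)phenyl]methanol (both C4 epimers), via 2,4,6-tris(methoxymethoxy)phenyllithium 23 (not isolated)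
Conditions: n-BuLi, THF, 0 °C; then 20, −78 °C
Reagents that add atoms: none
Why: Directed ortho-metalation between two OMOM groups followed by 1,2-addition of the aryllithium to the α-alkoxy aldehyde forms C4–C4a, and the new carbinol centre is left uncontrolled because it is oxidised next.

Step 14
Reactants: 24 {(4S,5S)-5-[2,4-bis(methoxymethoxy)-3,5-diprenylphenyl]-2,2-dimethyl-1,3-dioxolan-4-yl}[2,4,6-tris(methoxymethoxy)phenyl]methanol
Product: 25 {(4R,5S)-5-[2,4-bis(methoxymethoxy)-3,5-diprenylphenyl]-2,2-dimethyl-1,3-dioxolan-4-yl}[2,4,6-tris(methoxymethoxy)phenyl]methanone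
Conditions: Dess–Martin periodinane, NaHCO3, CH2Cl2, rt
Reagents that add atoms: none
Why: Dess–Martin oxidation of the doubly ortho-substituted benzylic alcohol gives the aryl ketone, removes the C4 stereocentre, and tolerates the electron-rich arenes and the prenyl groups.

Step 15
Reactants: 25 {(4R,5S)-5-[2,4-bis(methoxymethoxy)-3,5-diprenylphenyl]-2,2-dimethyl-1,3-dioxolan-4-yl}[2,4,6-tris(methoxymethoxy)phenyl]methanone
Product: 27 cathayanon I [(2R,3R)-2-(2,4-dihydroxy-3,5-diprenylphenyl)-3,5,7-trihydroxychroman-4-one], via open-chain dihydroxy ketone 26 (not isolated)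
Conditions: 3 M aq HCl, MeOH, 40 °C
Reagents that add atoms: none
Why: Acid solvolysis removes the five aryl MOM ethers and the ketal, and one of the two equivalent ortho hydroxyls of ring A replaces the benzylic C2 oxygen activated by O2' and O4', as in the known closure of MOM-protected chalcone epoxides and α,β-dioxygenated dihydrochalcones to dihydroflavonols; displacement of the 2S centre with inversion and prior ionisation at C2 both lead to the 2R,3R ring with aryl and hydroxyl diequatorial, the reversible C2–O1 bond corrects any cis isomer, and C3 takes no part.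

**Compound list**

1 | methyl acetoacetate | COC(=O)CC(C)=O | starting material
2 | prenyl bromide (1-bromo-3-methylbut-2-ene) | CC(C)=CCBr | starting material
3 | sodium lithium dianion of methyl acetoacetate | C=C([O-])C=C([O-])OC.[Na+].[Li+] | intermediate
4 | methyl 7-methyl-3-oxooct-6-enoate | COC(=O)CC(=O)CCC=C(C)C | intermediate
5 | methyl 7-methyl-2-prenyl-3-oxooct-6-enoate (racemic) | COC(=O)C(CC=C(C)C)C(=O)CCC=C(C)C | intermediate
6 | methyl 7-methyl-2-prenyl-3-(trimethylsilyloxy)octa-2,6-dienoate (E/Z mixture) | COC(=O)C(CC=C(C)C)=C(CCC=C(C)C)O[Si](C)(C)C | intermediate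
7 | lithium dienolate of 6 | COC([O-])=C(CC=C(C)C)C(O[Si](C)(C)C)=CCC=C(C)C.[Li+] | intermediate
8 | (3Z)-1-methoxy-2,4-diprenyl-1,3-bis(trimethylsilyloxy)buta-1,3-diene | COC(O[Si](C)(C)C)=C(CC=C(C)C)/C(O[Si](C)(C)C)=C/CC=C(C)C | intermediate
9 | methyl (S)-2,2-dimethyl-1,3-dioxolane-4-carboxylate | COC(=O)[C@@H]1COC(C)(C)O1 | starting material
10 | (S)-N-methoxy-N,2,2-trimethyl-1,3-dioxolane-4-carboxamide | CON(C)C(=O)[C@@H]1COC(C)(C)O1 | intermediate
11 | ethynylmagnesium bromide | C#C[Mg]Br | starting material
12 | bromomagnesium tetrahedral adduct of 10 and 11 | C#CC(O[Mg]Br)(N(C)OC)[C@@H]1COC(C)(C)O1 | intermediate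
13 | 1-[(4S)-2,2-dimethyl-1,3-dioxolan-4-yl]prop-2-yn-1-one | C#CC(=O)[C@@H]1COC(C)(C)O1 | intermediate
14 | [(4S)-2,2-dimethyl-1,3-dioxolan-4-yl][6-methoxy-3,5-diprenyl-4,6-bis(trimethylsilyloxy)cyclohexa-1,4-dien-1-yl]methanone (ring sp3 centres undefined) | COC1(O[Si](C)(C)C)C(CC=C(C)C)=C(O[Si](C)(C)C)C(CC=C(C)C)C=C1C(=O)[C@@H]2COC(C)(C)O2 | intermediate
15 | [(4S)-2,2-dimethyl-1,3-dioxolan-4-yl][3,5-diprenyl-2,4-bis(trimethylsilyloxy)phenyl]methanone | CC(C)=CCc1cc(C(=O)[C@@H]2COC(C)(C)O2)c(O[Si](C)(C)C)c(CC=C(C)C)c1O[Si](C)(C)C | intermediate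
16 | (2,4-dihydroxy-3,5-diprenylphenyl)[(4S)-2,2-dimethyl-1,3-dioxolan-4-yl]methanone | CC(C)=CCc1cc(C(=O)[C@@H]2COC(C)(C)O2)c(O)c(CC=C(C)C)c1O | intermediate
17 | [2,4-bis(methoxymethoxy)-3,5-diprenylphenyl][(4S)-2,2-dimethyl-1,3-dioxolan-4-yl]methanone | CC(C)=CCc1cc(C(=O)[C@@H]2COC(C)(C)O2)c(OCOC)c(CC=C(C)C)c1OCOC | intermediate
18 | (S)-[2,4-bis(methoxymethoxy)-3,5-diprenylphenyl][(4S)-2,2-dimethyl-1,3-dioxolan-4-yl]methanol | CC(C)=CCc1cc([C@H](O)[C@@H]2COC(C)(C)O2)c(OCOC)c(CC=C(C)C)c1OCOC | intermediate
19 | {(4S,5S)-5-[2,4-bis(methoxymethoxy)-3,5-diprenylphenyl]-2,2-dimethyl-1,3-dioxolan-4-yl}methanol | CC(C)=CCc1cc([C@@H]2OC(C)(C)O[C@H]2CO)c(OCOC)c(CC=C(C)C)c1OCOC | intermediate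
20 | (4R,5S)-5-[2,4-bis(methoxymethoxy)-3,5-diprenylphenyl]-2,2-dimethyl-1,3-dioxolane-4-carbaldehyde | CC(C)=CCc1cc([C@@H]2OC(C)(C)O[C@H]2C=O)c(OCOC)c(CC=C(C)C)c1OCOC | intermediate
21 | phloroglucinol | Oc1cc(O)cc(O)c1 | starting material
22 | 1,3,5-tris(methoxymethoxy)benzene | COCOc1cc(OCOC)cc(OCOC)c1 | intermediate
23 | 2,4,6-tris(methoxymethoxy)phenyllithium | [Li]c1c(OCOC)cc(OCOC)cc1OCOC | intermediate
24 | {(4S,5S)-5-[2,4-bis(methoxymethoxy)-3,5-diprenylphenyl]-2,2-dimethyl-1,3-dioxolan-4-yl}[2,4,6-tris(methoxymethoxy)phenyl]methanol (carbinol epimers) | CC(C)=CCc1cc([C@@H]2OC(C)(C)O[C@H]2C(O)c3c(OCOC)cc(OCOC)cc3OCOC)c(OCOC)c(CC=C(C)C)c1OCOC | intermediate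
25 | {(4R,5S)-5-[2,4-bis(methoxymethoxy)-3,5-diprenylphenyl]-2,2-dimethyl-1,3-dioxolan-4-yl}[2,4,6-tris(methoxymethoxy)phenyl]methanone | CC(C)=CCc1cc([C@@H]2OC(C)(C)O[C@H]2C(=O)c3c(OCOC)cc(OCOC)cc3OCOC)c(OCOC)c(CC=C(C)C)c1OCOC | intermediate
26 | (2R,3S)-3-(2,4-dihydroxy-3,5-diprenylphenyl)-2,3-dihydroxy-1-(2,4,6-trihydroxyphenyl)propan-1-one | CC(C)=CCc1cc([C@H](O)[C@@H](O)C(=O)c2c(O)cc(O)cc2O)c(O)c(CC=C(C)C)c1O | intermediate
27 | cathayanon I, (2R,3R)-2-(2,4-dihydroxy-3,5-diprenylphenyl)-3,5,7-trihydroxychroman-4-one | CC(C)=CCc1cc([C@H]2Oc3cc(O)cc(O)c3C(=O)[C@@H]2O)c(O)c(CC=C(C)C)c1O | target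

**Step count**

Total step count: 15. Longest linear sequence: 12 steps (1–4, 7–11, 13–15).

**Steps most likely to fail**

Step 7. The fully substituted diene may be consumed by hydrolysis or silyl transfer before it reacts. Alternatively, a conjugate addition may stall before the second bond forms.

The fallback runs from 10 back to 17. Ring B is taken from an arene, and the prenyl groups are placed by directed ortho-metalation.
- Resorcinol is protected with MOMCl and i-Pr2NEt to give 1,3-bis(methoxymethoxy)benzene F1.
- n-BuLi in THF at 0 °C deprotonates between the two acetal oxygens to give 2,6-bis(methoxymethoxy)phenyllithium F2. Alkylation with 2 (CuI cat.) gives 1,3-bis(methoxymethoxy)-2-prenylbenzene F3.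
- A second metalation (n-BuLi, TMEDA) next to an OMOM group gives 2,4-bis(methoxymethoxy)-3-prenylphenyllithium F4. Alkylation with 2 gives 1,3-bis(methoxymethoxy)-2,4-diprenylbenzene F5.
- The only position still flanked by an OMOM group is then lithiated to 2,4-bis(methoxymethoxy)-3,5-diprenylphenyllithium F6.
- Addition of F6 to Weinreb amide 10 gives the lithium tetrahedral adduct F7, which collapses on quenching to ketone 17, so step 8 is bypassed as well.

Step 10. The equilibrium may stop short of the internal dioxolane. Prolonged acid contact may also start exchange between the benzylic hydroxyl and the neighbouring MOM acetal.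

The fallback runs from 18 back to 19. The position of the ketal is enforced by blocking the primary oxygen.
- The terminal acetonide of 18 is hydrolysed (CeCl3·7H2O, oxalic acid, MeCN, rt) to (1S,2S)-1-[2,4-bis(methoxymethoxy)-3,5-diprenylphenyl]propane-1,2,3-triol F8.
- The primary hydroxyl is silylated selectively (t-BuMe2SiCl, imidazole, CH2Cl2, 0 °C) to give the 3-O-(tert-butyldimethylsilyl) diol F9.
- 2,2-Dimethoxypropane and pyridinium p-toluenesulfonate can then bridge only O2 and O3, giving the trans-acetonide silyl ether F10.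
- n-Bu4NF in THF releases 19.

Step 15. The freed ring B phenols may add to the neighbouring prenyl double bonds under acid catalysis, competing with the slower MOM cleavages. Equilibration to the trans ring may also be incomplete.

The fallback runs from 25 back to 27. The MOM ethers are removed without Brønsted acid, and the ring is closed afterwards.
- Me3SiOTf and 2,2'-bipyridyl in MeCN at 0 °C exchange aryl MOM ethers for aryl silyl ethers under buffered conditions, giving the pentakis(trimethylsilyl) ether F11.
- Addition of water hydrolyses F11 to the pentaphenol acetonide F12.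
- With O2' and O4' free, the benzylic C2–O bond of F12 should open on gentle warming in aqueous MeCN with pyridinium p-toluenesulfonate. This acidity is far below what is needed to protonate a trisubstituted alkene. A ring A hydroxyl then closes ring C to give 27.
- If the dioxolane opened earlier in this sequence, that would only bring the same closure forward.

**Further compounds**

F1 | step 7 | 1,3-bis(methoxymethoxy)benzene | COCOc1cccc(OCOC)c1
F2 | step 7 | 2,6-bis(methoxymethoxy)phenyllithium | [Li]c1c(OCOC)cccc1OCOC
F3 | step 7 | 1,3-bis(methoxymethoxy)-2-prenylbenzene | COCOc1cccc(OCOC)c1CC=C(C)C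
F4 | step 7 | 2,4-bis(methoxymethoxy)-3-prenylphenyllithium | [Li]c1ccc(OCOC)c(CC=C(C)C)c1OCOC
F5 | step 7 | 1,3-bis(methoxymethoxy)-2,4-diprenylbenzene | COCOc1ccc(CC=C(C)C)c(OCOC)c1CC=C(C)C
F6 | step 7 | 2,4-bis(methoxymethoxy)-3,5-diprenylphenyllithium | [Li]c1cc(CC=C(C)C)c(OCOC)c(CC=C(C)C)c1OCOC
F7 | step 7 | lithium tetrahedral adduct of F6 and 10 | [Li]OC(N(C)OC)(c1cc(CC=C(C)C)c(OCOC)c(CC=C(C)C)c1OCOC)[C@@H]2COC(C)(C)O2
F8 | step 10 | (1S,2S)-1-[2,4-bis(methoxymethoxy)-3,5-diprenylphenyl]propane-1,2,3-triol | CC(C)=CCc1cc([C@H](O)[C@@H](O)CO)c(OCOC)c(CC=C(C)C)c1OCOC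
F9 | step 10 | (1S,2S)-1-[2,4-bis(methoxymethoxy)-3,5-diprenylphenyl]-3-(tert-butyldimethylsilyloxy)propane-1,2-diol | CC(C)=CCc1cc([C@H](O)[C@@H](O)CO[Si](C)(C)C(C)(C)C)c(OCOC)c(CC=C(C)C)c1OCOC
F10 | step 10 | tert-butyldimethylsilyl ether of 19 (trans acetonide) | CC(C)=CCc1cc([C@@H]2OC(C)(C)O[C@H]2CO[Si](C)(C)C(C)(C)C)c(OCOC)c(CC=C(C)C)c1OCOC
F11 | step 15 | pentakis(trimethylsilyl) ether corresponding to 25 | CC(C)=CCc1cc([C@@H]2OC(C)(C)O[C@H]2C(=O)c3c(O[Si](C)(C)C)cc(O[Si](C)(C)C)cc3O[Si](C)(C)C)c(O[Si](C)(C)C)c(CC=C(C)C)c1O[Si](C)(C)C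
F12 | step 15 | {(4R,5S)-5-(2,4-dihydroxy-3,5-diprenylphenyl)-2,2-dimethyl-1,3-dioxolan-4-yl}(2,4,6-trihydroxyphenyl)methanone | CC(C)=CCc1cc([C@@H]2OC(C)(C)O[C@H]2C(=O)c3c(O)cc(O)cc3O)c(O)c(CC=C(C)C)c1O
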